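**Retrosynthetic overview**
- The side chain is built last by steps that form no ring: target ⇒ bis-silyl ether ⇒ α-aryloxy ketone (chelation-controlled reduction) ⇒ aryl Grignard reagent + (R)-aryloxypropanoate ⇒ Mitsunobu inversion of ethyl (S)-lactate on the single free phenol of a mono-silylated verrucosin-type tetrahydrofuran.
- Key disconnection: the C7'–O bond of the tetrahydrofuran, cut to a p-quinone methide at C7' plus the C7 hydroxyl. This is the ring-closing event of the 8–8' bis-quinone-methide biogenesis. The methide is raised in one flask from an all-cis γ-lactone, unprotected 4-lithioguaiacolate and hydride.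
- All-cis lactone ⇒ asymmetric transfer hydrogenation of a γ-keto acid ⇒ rhodium-catalysed enantioselective arylative opening of meso-2,3-dimethylsuccinic anhydride (sets C8 and C8') ⇒ 2,3-dimethylmaleic anhydride.
- Ring order: anhydride ring (bought, hydrogenated to the meso template) → γ-lactone (relay ring carrying C7) → tetrahydrofuran (closed last, sets C7' trans).
- All three aryl rings come from 4-bromo-2-methoxyphenol.

Assumption: the code CNP0171079.3 is taken to mean exactly the stereoisomer of the given SMILES, i.e. (7S,8R,8'S,7'S) in the tetrahydrofuran and erythro-(7''S,8''R) in the side chain (C7/C8 = free-phenol half, primes = etherified half, double primes = side chain).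

**Step 1**
Reactants: 1 4-bromo-2-methoxyphenol
Product: 2 (4-bromo-2-methoxyphenoxy)triisopropylsilane
Conditions: TIPSCl (1.1 equiv), imidazole (2 equiv), DMF, 25 °C
Reagents that add atoms: triisopropylsilyl chloride, CC(C)[Si](Cl)(C(C)C)C(C)C
Why: Imidazole-promoted O-silylation (silyl ether protection) gives a bulky aryl silyl ether that survives organolithium, Grignard, hydride and mildly acidic steps and falls to fluoride at the end; no stereocentre is involved.

**Step 2**
Reactants: 3 2,3-dimethylmaleic anhydride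
Product: 4 (3R,4S)-3,4-dimethyloxolane-2,5-dione (cis, meso)
Conditions: H2 (4 atm), Pd/C (10 wt% Pd), EtOAc, 25 °C
Reagents that add atoms: none
Why: Heterogeneous catalytic hydrogenation adds both hydrogens to one face of the tetrasubstituted alkene (syn addition), so only the cis (meso) anhydride forms.

**Step 3**
Reactants: 2 (4-bromo-2-methoxyphenoxy)triisopropylsilane; 4 (3R,4S)-3,4-dimethyloxolane-2,5-dione
Product: 7 (2S,3R)-4-[3-methoxy-4-(triisopropylsilyloxy)phenyl]-2,3-dimethyl-4-oxobutanoic acid, via aryllithium 5 (not isolated), via arylzinc triflate 6 (not isolated)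
Conditions: 2 (1.7 equiv), n-BuLi, THF, −78 °C; Zn(OTf)2, −78 → 0 °C; then 4, [Rh(cod)Cl]2 (4 mol%), TADDOL-derived N,N-dimethylphosphoramidite (8 mol%, antipode chosen to give (2S,3R)-7), THF, 50 °C; 1 M HCl work-up
Reagents that add atoms: none
Why: Rhodium-catalysed enantioselective desymmetrization of a meso anhydride by acyl cross-coupling with an arylzinc: the chiral monovalent rhodium complex inserts into one of the two enantiotopic C(acyl)–O bonds, transmetalation from zinc and reductive elimination give the aryl ketone, and the two methyl-bearing centres (never broken) emerge as (2S,3R), the ligand antipode fixing the absolute sense.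

**Step 4**
Reactants: 7 (2S,3R)-4-[3-methoxy-4-(triisopropylsilyloxy)phenyl]-2,3-dimethyl-4-oxobutanoic acid
Product: 9 (3S,4R,5S)-5-[3-methoxy-4-(triisopropylsilyloxy)phenyl]-3,4-dimethyloxolan-2-one, via hydroxy acid 8 (not isolated)
Conditions: RuCl[(S,S)-teth-TsDPEN] (2 mol%), HCO2H/Et3N (5:2), EtOAc, 40 °C
Reagents that add atoms: none
Why: Noyori–Ikariya asymmetric transfer hydrogenation of the aryl ketone followed by spontaneous γ-lactonization: the (S,S)-catalyst delivers hydride under catalyst control to give the (4S)-carbinol (the sense in which it gives (S)-1-arylethanols; here the anti-Felkin, syn isomer), and ring closure at the carboxyl carbon leaves that centre untouched, so the aryl group ends cis to both methyls.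

**Step 5**
Reactants: 9 (3S,4R,5S)-5-[3-methoxy-4-(triisopropylsilyloxy)phenyl]-3,4-dimethyloxolan-2-one; 1 4-bromo-2-methoxyphenol
Product: 14 4-{(2S,3S,4R,5S)-5-[3-methoxy-4-(triisopropylsilyloxy)phenyl]-3,4-dimethyloxolan-2-yl}-2-methoxyphenol, via dilithio guaiacolate 10 (not isolated), via keto phenol 11 (not isolated), via diol 12 (not isolated), via quinone methide 13 (not isolated)
Conditions: 1 (1.6 equiv), t-BuLi (4.8 equiv), THF, −78 °C; 9, −78 → 0 °C; LiBH4 (2 equiv), 0 → 25 °C; then 1 M aq. HCl to pH 2, 0 → 25 °C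
Reagents that add atoms: none
Why: Proposed new method: one-flask telescoping of three known events — 1,2-addition of the unprotected aryllithium to the lactone (the lithium hemiketalate resists over-addition), borohydride reduction of the resulting p-oxidoaryl ketone, and acid-triggered dehydration of the p-hydroxybenzylic alcohol to a p-quinone methide, which only the free-phenol ring can form and which the C4 hydroxyl captures in a 5-exo oxa-1,6-addition (the ring-closing event of the biogenetic bis-quinone-methide pathway); A(1,3) strain holds the C–H of the adjacent methyl-bearing carbon in the plane of the methide, so oxygen adds to the face that places the new aryl group trans to that methyl (also the thermodynamic isomer versus all-cis) while the pre-set carbinol centre is retained; closest known reaction type: acid-mediated cyclodehydration of 1-(4-hydroxyaryl)butane-1,4-diols to 2,5-diaryltetrahydrofuran lignans.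

**Step 6**
Reactants: 14 4-{(2S,3S,4R,5S)-5-[3-methoxy-4-(triisopropylsilyloxy)phenyl]-3,4-dimethyloxolan-2-yl}-2-methoxyphenol; 15 ethyl (2S)-2-hydroxypropanoate
Product: 16 ethyl (2R)-2-{4-[(2S,3S,4R,5S)-5-[3-methoxy-4-(triisopropylsilyloxy)phenyl]-3,4-dimethyloxolan-2-yl]-2-methoxyphenoxy}propanoate
Conditions: 15 (1.5 equiv), PPh3, DIAD, THF, 0 → 25 °C
Reagents that add atoms: none
Why: Mitsunobu etherification: the phenol (the only acidic O–H) displaces the activated lactate hydroxyl by SN2 with clean inversion, turning the (S)-lactate into the (R)-aryloxypropanoate that becomes C8''.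

**Step 7**
Reactants: 16 ethyl (2R)-2-{4-[(2S,3S,4R,5S)-5-[3-methoxy-4-(triisopropylsilyloxy)phenyl]-3,4-dimethyloxolan-2-yl]-2-methoxyphenoxy}propanoate; 2 (4-bromo-2-methoxyphenoxy)triisopropylsilane
Product: 19 (2R)-1-[3-methoxy-4-(triisopropylsilyloxy)phenyl]-2-{4-[(2S,3S,4R,5S)-5-[3-methoxy-4-(triisopropylsilyloxy)phenyl]-3,4-dimethyloxolan-2-yl]-2-methoxyphenoxy}propan-1-one, via Weinreb amide 17 (not isolated), via arylmagnesium bromide 18 (not isolated)
Conditions: MeNH(OMe)·HCl (1.5 equiv), i-PrMgCl (3 equiv), THF, −20 °C; then 18 (2.5 equiv, made in a second flask from 2, Mg turnings, cat. I2, THF, 25 → 45 °C, added by cannula), −20 → 0 °C; aq. NH4Cl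
Reagents that add atoms: none
Why: Weinreb ketone synthesis run in one flask: the magnesium amide converts the ester into the N-methoxy-N-methylamide, whose chelated tetrahedral magnesium adduct with the aryl Grignard reagent (formed by direct magnesium insertion into the aryl bromide) collapses only on quench, so mono-addition gives the ketone, and the weakly basic Grignard reagent does not deprotonate the α-aryloxy stereocentre.

**Step 8**
Reactants: 19 (2R)-1-[3-methoxy-4-(triisopropylsilyloxy)phenyl]-2-{4-[(2S,3S,4R,5S)-5-[3-methoxy-4-(triisopropylsilyloxy)phenyl]-3,4-dimethyloxolan-2-yl]-2-methoxyphenoxy}propan-1-one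
Product: 20 (1S,2R)-1-[3-methoxy-4-(triisopropylsilyloxy)phenyl]-2-{4-[(2S,3S,4R,5S)-5-[3-methoxy-4-(triisopropylsilyloxy)phenyl]-3,4-dimethyloxolan-2-yl]-2-methoxyphenoxy}propan-1-ol
Conditions: Zn(BH4)2, Et2O/THF, −20 → 0 °C; aq. NH4Cl
Reagents that add atoms: none
Why: Chelation-controlled (Cram chelate) hydride reduction: zinc bridges the carbonyl and α-aryloxy oxygens and hydride enters from the face of the α-hydrogen, giving the (1S,2R) erythro (anti) alcohol.

**Step 9**
Reactants: 20 (1S,2R)-1-[3-methoxy-4-(triisopropylsilyloxy)phenyl]-2-{4-[(2S,3S,4R,5S)-5-[3-methoxy-4-(triisopropylsilyloxy)phenyl]-3,4-dimethyloxolan-2-yl]-2-methoxyphenoxy}propan-1-ol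
Product: 21 (1S,2R)-1-(4-hydroxy-3-methoxyphenyl)-2-{4-[(2S,3S,4R,5S)-5-(4-hydroxy-3-methoxyphenyl)-3,4-dimethyloxolan-2-yl]-2-methoxyphenoxy}propan-1-ol (CNP0171079.3)
Conditions: TBAF (2.5 equiv), AcOH (2.5 equiv), THF, 0 °C
Reagents that add atoms: none
Why: Fluoride-induced cleavage of both aryl silyl ethers (driven by Si–F bond formation), buffered with acetic acid so that the phenoxides cannot start quinone methide chemistry at the benzylic alcohol or the tetrahydrofuran; no stereocentre is touched.

**Compound list**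
1 | 4-bromo-2-methoxyphenol | COc1cc(Br)ccc1O | starting material
2 | (4-bromo-2-methoxyphenoxy)triisopropylsilane | COc1cc(Br)ccc1O[Si](C(C)C)(C(C)C)C(C)C | intermediate
3 | 2,3-dimethylmaleic anhydride (3,4-dimethylfuran-2,5-dione) | CC1=C(C)C(=O)OC1=O | starting material
4 | (3R,4S)-3,4-dimethyloxolane-2,5-dione (cis, meso) | C[C@H]1C(=O)OC(=O)[C@H]1C | intermediate
5 | [3-methoxy-4-(triisopropylsilyloxy)phenyl]lithium | [Li]c1ccc(O[Si](C(C)C)(C(C)C)C(C)C)c(OC)c1 | intermediate
6 | [3-methoxy-4-(triisopropylsilyloxy)phenyl]zinc trifluoromethanesulfonate | FC(F)(F)S(=O)(=O)O[Zn]c1ccc(O[Si](C(C)C)(C(C)C)C(C)C)c(OC)c1 | intermediate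
7 | (2S,3R)-4-[3-methoxy-4-(triisopropylsilyloxy)phenyl]-2,3-dimethyl-4-oxobutanoic acid | COc1cc(C(=O)[C@H](C)[C@H](C)C(=O)O)ccc1O[Si](C(C)C)(C(C)C)C(C)C | intermediate
8 | (2S,3R,4S)-4-hydroxy-4-[3-methoxy-4-(triisopropylsilyloxy)phenyl]-2,3-dimethylbutanoic acid | COc1cc([C@@H](O)[C@H](C)[C@H](C)C(=O)O)ccc1O[Si](C(C)C)(C(C)C)C(C)C | intermediate
9 | (3S,4R,5S)-5-[3-methoxy-4-(triisopropylsilyloxy)phenyl]-3,4-dimethyloxolan-2-one (all-cis) | COc1cc([C@H]2OC(=O)[C@@H](C)[C@H]2C)ccc1O[Si](C(C)C)(C(C)C)C(C)C | intermediate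
10 | lithium 4-lithio-2-methoxyphenolate | [Li]Oc1ccc([Li])cc1OC | intermediate
11 | (2S,3R,4S)-4-hydroxy-1-(4-hydroxy-3-methoxyphenyl)-4-[3-methoxy-4-(triisopropylsilyloxy)phenyl]-2,3-dimethylbutan-1-one (formed as its lithium salts) | COc1cc([C@@H](O)[C@H](C)[C@H](C)C(=O)c2ccc(O)c(OC)c2)ccc1O[Si](C(C)C)(C(C)C)C(C)C | intermediate
12 | (2S,3R,4S)-1-(4-hydroxy-3-methoxyphenyl)-4-[3-methoxy-4-(triisopropylsilyloxy)phenyl]-2,3-dimethylbutane-1,4-diol (both C1 epimers) | COc1cc([C@@H](O)[C@H](C)[C@H](C)C(O)c2ccc(O)c(OC)c2)ccc1O[Si](C(C)C)(C(C)C)C(C)C | intermediate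
13 | p-quinone methide of 12: 4-alkylidene-2-methoxycyclohexa-2,5-dien-1-one in which C1 of 12 is the exocyclic methide carbon; the C4 carbinol and both methyl-bearing centres are unchanged | COc1cc([C@@H](O)[C@H](C)[C@H](C)C=C2C=CC(=O)C(OC)=C2)ccc1O[Si](C(C)C)(C(C)C)C(C)C | intermediate
14 | 4-{(2S,3S,4R,5S)-5-[3-methoxy-4-(triisopropylsilyloxy)phenyl]-3,4-dimethyloxolan-2-yl}-2-methoxyphenol | COc1cc([C@H]2O[C@H](c3ccc(O)c(OC)c3)[C@@H](C)[C@H]2C)ccc1O[Si](C(C)C)(C(C)C)C(C)C | intermediate
15 | ethyl (2S)-2-hydroxypropanoate (ethyl (S)-lactate) | CCOC(=O)[C@H](C)O | starting material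
16 | ethyl (2R)-2-{4-[(2S,3S,4R,5S)-5-[3-methoxy-4-(triisopropylsilyloxy)phenyl]-3,4-dimethyloxolan-2-yl]-2-methoxyphenoxy}propanoate | COc1cc([C@H]2O[C@H](c3ccc(O[C@H](C)C(=O)OCC)c(OC)c3)[C@@H](C)[C@H]2C)ccc1O[Si](C(C)C)(C(C)C)C(C)C | intermediate
17 | (2R)-N-methoxy-N-methyl-2-{4-[(2S,3S,4R,5S)-5-[3-methoxy-4-(triisopropylsilyloxy)phenyl]-3,4-dimethyloxolan-2-yl]-2-methoxyphenoxy}propanamide | COc1cc([C@H]2O[C@H](c3ccc(O[C@H](C)C(=O)N(C)OC)c(OC)c3)[C@@H](C)[C@H]2C)ccc1O[Si](C(C)C)(C(C)C)C(C)C | intermediate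
18 | [3-methoxy-4-(triisopropylsilyloxy)phenyl]magnesium bromide | COc1cc([Mg]Br)ccc1O[Si](C(C)C)(C(C)C)C(C)C | intermediate
19 | (2R)-1-[3-methoxy-4-(triisopropylsilyloxy)phenyl]-2-{4-[(2S,3S,4R,5S)-5-[3-methoxy-4-(triisopropylsilyloxy)phenyl]-3,4-dimethyloxolan-2-yl]-2-methoxyphenoxy}propan-1-one | COc1cc([C@H]2O[C@H](c3ccc(O[C@H](C)C(=O)c4ccc(O[Si](C(C)C)(C(C)C)C(C)C)c(OC)c4)c(OC)c3)[C@@H](C)[C@H]2C)ccc1O[Si](C(C)C)(C(C)C)C(C)C | intermediate
20 | (1S,2R)-1-[3-methoxy-4-(triisopropylsilyloxy)phenyl]-2-{4-[(2S,3S,4R,5S)-5-[3-methoxy-4-(triisopropylsilyloxy)phenyl]-3,4-dimethyloxolan-2-yl]-2-methoxyphenoxy}propan-1-ol | COc1cc([C@H]2O[C@H](c3ccc(O[C@H](C)[C@@H](O)c4ccc(O[Si](C(C)C)(C(C)C)C(C)C)c(OC)c4)c(OC)c3)[C@@H](C)[C@H]2C)ccc1O[Si](C(C)C)(C(C)C)C(C)C | intermediate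
21 | (1S,2R)-1-(4-hydroxy-3-methoxyphenyl)-2-{4-[(2S,3S,4R,5S)-5-(4-hydroxy-3-methoxyphenyl)-3,4-dimethyloxolan-2-yl]-2-methoxyphenoxy}propan-1-ol | COc1cc([C@H]2O[C@H](c3ccc(O[C@H](C)[C@@H](O)c4ccc(O)c(OC)c4)c(OC)c3)[C@@H](C)[C@H]2C)ccc1O | target

**Step count and risks**
Total step count: 9. Longest linear sequence: 8 (steps 1, 3, 4, 5, 6, 7, 8, 9; step 2 is a one-step side branch).

The three steps most likely to fail:

Step 5 (one-flask arylation, reduction and quinone-methide ring closure). Risks are over-addition or enolization in the aryllithium step, sluggish reduction of the p-oxidoaryl ketone, and competing acid ionization of the silyloxy-aryl carbinol, which would give the 2,5-cis (galgravin-type) isomer. The fallback sets out from 9 (with 10 made from 1 as before) and comes back at 14. The addition is quenched cold and keto phenol 11 is isolated; it equilibrates with its cyclic hemiketal. BF3·OEt2 and Et3SiH in CH2Cl2 at −78 °C reduce the derived 2-aryloxolanylium ion by hydride delivery to the open face opposite the three cis substituents, giving the all-cis tetrahydrofuran 4-{(2R,3S,4R,5S)-5-[3-methoxy-4-(triisopropylsilyloxy)phenyl]-3,4-dimethyloxolan-2-yl}-2-methoxyphenol F1. KHMDS (1.05 equiv) in THF/DMSO at 60 °C, a non-nucleophilic base that spares the aryl silyl ether, then lets the potassium phenoxide open the benzylic C2–O bond to quinone methide 13 (retro-oxa-Michael) and reclose to the thermodynamically preferred 2,3-trans isomer 14. Only the free-phenol centre can epimerize under base, so here the ring is made by hemiketal reduction and the quinone methide only corrects C7'.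

Step 4 (catalyst-controlled reduction against the Felkin–Anh preference of an α-branched aryl ketone). Risks are low rate and eroded diastereoselectivity. The fallback sets out from 7 and comes back at 9. LiBH(s-Bu)3 in THF at −78 °C reduces the ketone with substrate (Felkin–Anh) control to the anti alcohol (2S,3R,4R)-4-hydroxy-4-[3-methoxy-4-(triisopropylsilyloxy)phenyl]-2,3-dimethylbutanoic acid F2. This is worked up cold and closed under Mitsunobu conditions (PPh3, DIAD, THF, 0 °C), where the carboxylate displaces the activated benzylic oxygen with inversion to give the all-cis lactone 9.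

Step 3 (rhodium-catalysed desymmetrization with an electron-rich, silyloxy-substituted arylzinc). Risks are modest enantioselectivity and sensitivity to the quality of the zinc reagent; the ee can be upgraded by crystallizing 7 or 9. The fallback sets out from 4 and comes back at 7. Cinchona-alkaloid-catalysed methanolysis ((DHQD)2AQN or its pseudo-enantiomer, MeOH, Et2O, −20 °C) gives the half-ester (2R,3S)-4-methoxy-2,3-dimethyl-4-oxobutanoic acid F3. Oxalyl chloride with catalytic DMF gives the acid chloride methyl (2S,3R)-4-chloro-2,3-dimethyl-4-oxobutanoate F4. Pd(PPh3)4-catalysed acylation of arylzinc 6 (Negishi-type ketone synthesis, zerovalent palladium) gives the keto ester methyl (2S,3R)-4-[3-methoxy-4-(triisopropylsilyloxy)phenyl]-2,3-dimethyl-4-oxobutanoate F5. Me3SnOH in 1,2-dichloroethane at 60 °C cleaves the methyl ester without epimerization to give 7.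

**Further compounds**
F1 | step 5 | 4-{(2R,3S,4R,5S)-5-[3-methoxy-4-(triisopropylsilyloxy)phenyl]-3,4-dimethyloxolan-2-yl}-2-methoxyphenol | COc1cc([C@H]2O[C@@H](c3ccc(O)c(OC)c3)[C@@H](C)[C@H]2C)ccc1O[Si](C(C)C)(C(C)C)C(C)C
F2 | step 4 | (2S,3R,4R)-4-hydroxy-4-[3-methoxy-4-(triisopropylsilyloxy)phenyl]-2,3-dimethylbutanoic acid | COc1cc([C@H](O)[C@H](C)[C@H](C)C(=O)O)ccc1O[Si](C(C)C)(C(C)C)C(C)C
F3 | step 3 | (2R,3S)-4-methoxy-2,3-dimethyl-4-oxobutanoic acid | COC(=O)[C@@H](C)[C@@H](C)C(=O)O
F4 | step 3 | methyl (2S,3R)-4-chloro-2,3-dimethyl-4-oxobutanoate | COC(=O)[C@@H](C)[C@@H](C)C(=O)Cl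
F5 | step 3 | methyl (2S,3R)-4-[3-methoxy-4-(triisopropylsilyloxy)phenyl]-2,3-dimethyl-4-oxobutanoate | COC(=O)[C@@H](C)[C@@H](C)C(=O)c1ccc(O[Si](C(C)C)(C(C)C)C(C)C)c(OC)c1
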